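**Assumption:** the SMILES is taken as drawn, i.e. a (1S) benzylic centre on a (1R,4R,4aS,6S,8aR) trans-decalin whose C4 hydroxyl is cis to the angular methyl. The sense of induction of the chiral catalyst in step 3 is assigned by analogy and has not been verified; the antipodal ligand would be used if it proves opposite. In step 10 whichever biphenol enantiomer delivers the drawn configuration is taken.

## Retrosynthetic overview

1. Target ⇐ face-selective hydrogenation of a 1,7-diene ⇐ C1–benzylic bond made by boron-to-carbon alkenyl transfer onto the o-quinone methide formed from 2,4,6-trihydroxyisophthalaldehyde and isovaleraldehyde.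
2. Alkenylboronic acid ⇐ enol triflate ⇐ conjugate reduction of a 4-hydroxy-4-methyl enone ⇐ methyl addition to a trans-fused enedione.
3. Enedione ⇐ angular methylation, ketal hydrolysis and ring-fusion epimerization of a cis Diels–Alder adduct.
4. Key step: catalytic enantioselective Diels–Alder reaction that desymmetrizes 4,4-dimethoxycyclohexa-2,5-dienone (from oxidative dearomatization of 4-methoxyphenol) with a 2-substituted butadiene.
5. Ring order: ring A comes from the arene, ring B is closed onto it in the Diels–Alder step, and the phloroglucinol ring is carried in intact.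

## Route

Step 1
Reactants: 1 4-methoxyphenol
Product: 2 4,4-dimethoxycyclohexa-2,5-dien-1-one
Conditions: PhI(OAc)2, MeOH, 0 °C
Reagents that add atoms: methanol, CO
Why: Two-electron oxidation of the phenol by trivalent iodine gives a phenoxonium ion that methanol traps at the para carbon (oxidative dearomatization to the quinone monoketal), giving a symmetric cross-conjugated dienone with two equivalent enone C=C bonds.

Step 2
Reactants: 3 trimethyl[(2-methylbut-3-yn-2-yl)oxy]silane; 4 ethylene
Product: 5 trimethyl[(2-methyl-3-methylidenepent-4-en-2-yl)oxy]silane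
Conditions: second-generation Grubbs catalyst RuCl2(=CHPh)(PCy3)(H2IMes) (5 mol%), ethylene (4 bar), CH2Cl2, 40 °C
Reagents that add atoms: none
Why: Ethylene–alkyne cross enyne metathesis inserts both ethylene carbons across the terminal alkyne and gives the 2-substituted buta-1,3-diene without co-product, the silyl ether keeping the tertiary alcohol masked.

Step 3
Reactants: 2 4,4-dimethoxycyclohexa-2,5-dien-1-one; 5 trimethyl[(2-methyl-3-methylidenepent-4-en-2-yl)oxy]silane
Product: 6 (4aR,8aS)-4,4-dimethoxy-6-{2-[(trimethylsilyl)oxy]propan-2-yl}-4a,5,8,8a-tetrahydronaphthalen-1(4H)-one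
Conditions: (S)-BINOL/TiCl2(OiPr)2 (10 mol%), 4 Å MS, CH2Cl2, 0 °C → rt
Reagents that add atoms: none
Why: Mikami-type BINOL–titanium Lewis acid-catalysed Diels–Alder reaction in which the carbonyl-bound chiral catalyst selects one of the enantiotopic faces of an enone C=C bond (desymmetrization), the CH2 terminus next to the substituted diene carbon bonds to the enone β-carbon ("para" orientation, side chain 1,4 to C8a), and suprafacial addition gives the cis ring fusion.

Step 4
Reactants: 6 (4aR,8aS)-4,4-dimethoxy-6-{2-[(trimethylsilyl)oxy]propan-2-yl}-4a,5,8,8a-tetrahydronaphthalen-1(4H)-one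
Product: 7 (4aR,8aS)-4,4-dimethoxy-8a-methyl-6-{2-[(trimethylsilyl)oxy]propan-2-yl}-4a,5,8,8a-tetrahydronaphthalen-1(4H)-one
Conditions: LiN(SiMe3)2, THF, −78 °C; MeI, −78 → 0 °C
Reagents that add atoms: iodomethane, CI
Why: Only C8a–H is enolizable (C2 is vinylic, C4 is fully substituted), so a single cross-conjugated enolate forms and is C-methylated on the convex face, cis to the C4a hydrogen (angular enolate alkylation), which fixes the quaternary centre; any trans-methylated diastereomer is removed by chromatography before the next step.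

Step 5
Reactants: 7 (4aR,8aS)-4,4-dimethoxy-8a-methyl-6-{2-[(trimethylsilyl)oxy]propan-2-yl}-4a,5,8,8a-tetrahydronaphthalen-1(4H)-one
Product: 9 (4aS,8aS)-7-(2-hydroxypropan-2-yl)-4a-methyl-4a,5,8,8a-tetrahydronaphthalene-1,4-dione, via cis-enedione 8 (not isolated)
Conditions: aq. HCl (1 M), THF, 0 °C → rt; then DBU (0.3 equiv), CH2Cl2, rt
Reagents that add atoms: water, O
Why: Mild acid hydrolyses the allylic dimethyl ketal and the silyl ether, and because the enedione has only one enolizable position (the ring-fusion CH, with aromatization blocked by the quaternary carbon) base epimerizes the cis adduct to the trans-fused isomer expected to be more stable (enolization/epimerization as in the cis-to-trans isomerization of angular-methyl quinone adducts).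

Step 6
Reactants: 9 (4aS,8aS)-7-(2-hydroxypropan-2-yl)-4a-methyl-4a,5,8,8a-tetrahydronaphthalene-1,4-dione
Product: 10 (4R,4aS,8aS)-4-hydroxy-6-(2-hydroxypropan-2-yl)-4,8a-dimethyl-4a,5,8,8a-tetrahydronaphthalen-1(4H)-one
Conditions: MeMgBr (2.3 equiv), CeCl3, THF, −78 °C
Reagents that add atoms: methylmagnesium bromide, C[Mg]Br
Why: Organocerium 1,2-addition takes place at the carbonyl remote from the quaternary carbon and from the face opposite the axial angular methyl (equatorial attack), so the new methyl is equatorial and the tertiary hydroxyl axial, cis to the angular methyl (4R).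

Step 7
Reactants: 10 (4R,4aS,8aS)-4-hydroxy-6-(2-hydroxypropan-2-yl)-4,8a-dimethyl-4a,5,8,8a-tetrahydronaphthalen-1(4H)-one
Product: 11 (4R,4aS,8aS)-4-hydroxy-6-(2-hydroxypropan-2-yl)-4,8a-dimethyl-3,4,4a,5,8,8a-hexahydronaphthalen-1-yl trifluoromethanesulfonate
Conditions: LiBH(s-Bu)3 (1.3 equiv), THF, −78 °C; then PhNTf2, −78 → 0 °C
Reagents that add atoms: N-phenylbis(trifluoromethanesulfonimide), O=S(=O)(N(c1ccccc1)S(=O)(=O)C(F)(F)F)C(F)(F)F
Why: The bulky trialkylborohydride adds hydride in conjugate fashion (1,2-attack is blocked by the neighbouring quaternary carbon) to give the regiodefined enolate, which is O-sulfonylated to the enol triflate (1,4-reduction/enolate trapping), the tertiary hydroxyls being too weakly acidic to quench the enolate at low temperature.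

Step 8
Reactants: 11 (4R,4aS,8aS)-4-hydroxy-6-(2-hydroxypropan-2-yl)-4,8a-dimethyl-3,4,4a,5,8,8a-hexahydronaphthalen-1-yl trifluoromethanesulfonate
Product: 13 [(4R,4aS,8aS)-4-hydroxy-6-(2-hydroxypropan-2-yl)-4,8a-dimethyl-3,4,4a,5,8,8a-hexahydronaphthalen-1-yl]boronic acid, via pinacol boronate 12 (not isolated)
Conditions: B2pin2, PdCl2(dppf) (5 mol%), KOAc, 1,4-dioxane, 80 °C; then NaIO4, NH4OAc, acetone/H2O, rt
Reagents that add atoms: bis(pinacolato)diboron, CC1(C)OB(OC1(C)C)B1OC(C)(C)C(C)(C)O1; water, O
Why: Miyaura borylation (oxidative addition of zerovalent palladium into the C–OTf bond, transmetalation with acetate-activated diboron, reductive elimination) followed by periodate cleavage of the pinacol unit gives the free alkenylboronic acid needed for ligand exchange at boron in step 10.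

Step 9
Reactants: 14 phloroglucinol (benzene-1,3,5-triol)
Product: 15 2,4,6-trihydroxybenzene-1,3-dicarbaldehyde
Conditions: POCl3 (2.2 equiv), DMF, 1,4-dioxane, 0 °C → rt; then H2O
Reagents that add atoms: N,N-dimethylformamide, CN(C)C=O; water, O
Why: Double Vilsmeier–Haack formylation of the highly activated ring, the third position being spared by stoichiometry and by deactivation through the two formyl groups.

Step 10
Reactants: 13 [(4R,4aS,8aS)-4-hydroxy-6-(2-hydroxypropan-2-yl)-4,8a-dimethyl-3,4,4a,5,8,8a-hexahydronaphthalen-1-yl]boronic acid; 15 2,4,6-trihydroxybenzene-1,3-dicarbaldehyde; 16 3-methylbutanal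
Product: 18 5-[(1S)-1-[(4R,4aS,8aS)-4-hydroxy-6-(2-hydroxypropan-2-yl)-4,8a-dimethyl-3,4,4a,5,8,8a-hexahydronaphthalen-1-yl]-3-methylbutyl]-2,4,6-trihydroxybenzene-1,3-dicarbaldehyde, via o-quinone methide 17 (not isolated)
Conditions: 3,3′-Br2-BINOL (20 mol%; enantiomer chosen for the (1S) benzylic centre), 4 Å MS, PhCF3, 50 °C
Reagents that add atoms: none
Why: Proposed new method: the boronic acid condenses with a phenolic OH of 15 and with the aldehyde to a 1,3,2-benzodioxaborin (Nagata-type ortho-hydroxyalkylation), ionization of its benzylic C–O bond gives o-quinone methide 17 still held on boron through the phenoxide, and the alkenyl group migrates from tetracoordinate boron to the exocyclic carbon through a six-membered transition state with retention of the C1=C2 alkene (Petasis-type transfer; closest known reaction type is the biphenol-catalysed enantioselective addition of alkenyl boronates to o-quinone methides), the boron-bound chiral biphenol setting the (1S) benzylic centre.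

Step 11
Reactants: 18 5-[(1S)-1-[(4R,4aS,8aS)-4-hydroxy-6-(2-hydroxypropan-2-yl)-4,8a-dimethyl-3,4,4a,5,8,8a-hexahydronaphthalen-1-yl]-3-methylbutyl]-2,4,6-trihydroxybenzene-1,3-dicarbaldehyde
Product: 19 5-[(1S)-1-[(1R,4R,4aS,6S,8aR)-4-hydroxy-6-(2-hydroxypropan-2-yl)-4,8a-dimethyldecahydronaphthalen-1-yl]-3-methylbutyl]-2,4,6-trihydroxybenzene-1,3-dicarbaldehyde
Conditions: H2 (40 bar), Pd/C (10%), EtOAc, rt
Reagents that add atoms: none
Why: Heterogeneous catalytic hydrogenation delivers hydrogen to both trisubstituted alkenes from the face opposite the axial angular methyl and the axial C4 hydroxyl, giving the equatorial C1 side chain (1R) and the equatorial C6 hydroxyisopropyl group (6S), while the strongly hydrogen-bonded aryl aldehydes (vinylogous acids) are expected to survive.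

## Compound list

1 | 4-methoxyphenol | COc1ccc(O)cc1 | starting material
2 | 4,4-dimethoxycyclohexa-2,5-dien-1-one | COC1(OC)C=CC(=O)C=C1 | intermediate
3 | trimethyl[(2-methylbut-3-yn-2-yl)oxy]silane | C#CC(C)(C)O[Si](C)(C)C | starting material
4 | ethylene | C=C | starting material
5 | trimethyl[(2-methyl-3-methylidenepent-4-en-2-yl)oxy]silane | C=CC(=C)C(C)(C)O[Si](C)(C)C | intermediate
6 | (4aR,8aS)-4,4-dimethoxy-6-{2-[(trimethylsilyl)oxy]propan-2-yl}-4a,5,8,8a-tetrahydronaphthalen-1(4H)-one | O=C1C=CC(OC)(OC)[C@@H]2CC(C(C)(C)O[Si](C)(C)C)=CC[C@H]12 | intermediate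
7 | (4aR,8aS)-4,4-dimethoxy-8a-methyl-6-{2-[(trimethylsilyl)oxy]propan-2-yl}-4a,5,8,8a-tetrahydronaphthalen-1(4H)-one | O=C1C=CC(OC)(OC)[C@@H]2CC(C(C)(C)O[Si](C)(C)C)=CC[C@]12C | intermediate
8 | (4aS,8aR)-7-(2-hydroxypropan-2-yl)-4a-methyl-4a,5,8,8a-tetrahydronaphthalene-1,4-dione (cis-enedione) | O=C1C=CC(=O)[C@@H]2CC(C(C)(C)O)=CC[C@]12C | intermediate (not isolated)
9 | (4aS,8aS)-7-(2-hydroxypropan-2-yl)-4a-methyl-4a,5,8,8a-tetrahydronaphthalene-1,4-dione (trans-enedione) | O=C1C=CC(=O)[C@H]2CC(C(C)(C)O)=CC[C@]12C | intermediate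
10 | (4R,4aS,8aS)-4-hydroxy-6-(2-hydroxypropan-2-yl)-4,8a-dimethyl-4a,5,8,8a-tetrahydronaphthalen-1(4H)-one | O=C1C=C[C@@](C)(O)[C@H]2CC(C(C)(C)O)=CC[C@]12C | intermediate
11 | (4R,4aS,8aS)-4-hydroxy-6-(2-hydroxypropan-2-yl)-4,8a-dimethyl-3,4,4a,5,8,8a-hexahydronaphthalen-1-yl trifluoromethanesulfonate | O=S(=O)(OC1=CC[C@@](C)(O)[C@H]2CC(C(C)(C)O)=CC[C@]12C)C(F)(F)F | intermediate
12 | 2-[(4R,4aS,8aS)-4-hydroxy-6-(2-hydroxypropan-2-yl)-4,8a-dimethyl-3,4,4a,5,8,8a-hexahydronaphthalen-1-yl]-4,4,5,5-tetramethyl-1,3,2-dioxaborolane (pinacol boronate) | CC1(C)OB(OC1(C)C)C1=CC[C@@](C)(O)[C@H]2CC(C(C)(C)O)=CC[C@]12C | intermediate (not isolated)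
13 | [(4R,4aS,8aS)-4-hydroxy-6-(2-hydroxypropan-2-yl)-4,8a-dimethyl-3,4,4a,5,8,8a-hexahydronaphthalen-1-yl]boronic acid | OB(O)C1=CC[C@@](C)(O)[C@H]2CC(C(C)(C)O)=CC[C@]12C | intermediate
14 | phloroglucinol (benzene-1,3,5-triol) | Oc1cc(O)cc(O)c1 | starting material
15 | 2,4,6-trihydroxybenzene-1,3-dicarbaldehyde | O=Cc1c(O)cc(O)c(C=O)c1O | intermediate
16 | 3-methylbutanal | CC(C)CC=O | starting material
17 | 2,4-dihydroxy-5-(3-methylbutylidene)-6-oxocyclohexa-1,3-diene-1,3-dicarbaldehyde (o-quinone methide) | CC(C)CC=C1C(=O)C(C=O)=C(O)C(C=O)=C1O | intermediate (not isolated)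
18 | 5-[(1S)-1-[(4R,4aS,8aS)-4-hydroxy-6-(2-hydroxypropan-2-yl)-4,8a-dimethyl-3,4,4a,5,8,8a-hexahydronaphthalen-1-yl]-3-methylbutyl]-2,4,6-trihydroxybenzene-1,3-dicarbaldehyde | CC(C)C[C@H](c1c(O)c(C=O)c(O)c(C=O)c1O)C1=CC[C@@](C)(O)[C@H]2CC(C(C)(C)O)=CC[C@]12C | intermediate
19 | 5-[(1S)-1-[(1R,4R,4aS,6S,8aR)-4-hydroxy-6-(2-hydroxypropan-2-yl)-4,8a-dimethyldecahydronaphthalen-1-yl]-3-methylbutyl]-2,4,6-trihydroxybenzene-1,3-dicarbaldehyde | CC(C)C[C@H](c1c(O)c(C=O)c(O)c(C=O)c1O)[C@H]1CC[C@@](C)(O)[C@H]2C[C@@H](C(C)(C)O)CC[C@]12C | target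

## Step count and risks

Total: 11 steps. Longest linear sequence: 9 steps (1, 3, 4, 5, 6, 7, 8, 10, 11).

The three steps most likely to fail are 10, 11 and 7.

**Step 10.** The hindered alkenyl group may transfer slowly, the ring-B alkene may compete for the quinone methide, and the biphenol may not override the substrate's own bias at the benzylic carbon. The fallback sets out from 15 and 16. They are condensed with morpholine to the isolable Mannich base 2,4,6-trihydroxy-5-[3-methyl-1-(morpholin-4-yl)butyl]benzene-1,3-dicarbaldehyde F3, a storable quinone methide precursor. F3 is then combined with boronic acid 13 under monovalent rhodium catalysis ([RhCl(C2H4)2]2, a chiral diene ligand, aqueous KOH, dioxane). The alkenyl–rhodium species adds 1,4 to the quinone methide released by loss of morpholine, with the metal's ligand controlling the benzylic centre, and the route is rejoined at 18.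

**Step 11.** The C1=C2 alkene is very hindered, and forcing conditions may reduce the aldehydes or hydrogenolyse the allylic tertiary alcohol. The fallback sets out from 13 and postpones the formyl groups. The same boron-templated coupling is run with phloroglucinol 14 and 16 to give 2-[(1S)-1-[(4R,4aS,8aS)-4-hydroxy-6-(2-hydroxypropan-2-yl)-4,8a-dimethyl-3,4,4a,5,8,8a-hexahydronaphthalen-1-yl]-3-methylbutyl]benzene-1,3,5-triol F4. F4 is hydrogenated without any aldehyde present to 2-[(1S)-1-[(1R,4R,4aS,6S,8aR)-4-hydroxy-6-(2-hydroxypropan-2-yl)-4,8a-dimethyldecahydronaphthalen-1-yl]-3-methylbutyl]benzene-1,3,5-triol F5. F5 is then formylated twice under basic magnesium phenoxide conditions (MgCl2, Et3N, paraformaldehyde, MeCN), which spare the tertiary alcohols, and this gives 19 directly.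

**Step 7.** Hydride delivery to a β-carbon that sits next to a fully substituted carbinol, with two free hydroxyls present, may be slow or unselective. The fallback sets out from 9. Zn dust in AcOH reduces the enedione C=C to the trans-fused saturated dione (4aS,8aS)-7-(2-hydroxypropan-2-yl)-4a-methyl-2,3,4a,5,8,8a-hexahydronaphthalene-1,4-dione F1. MeMgBr/CeCl3 then adds to the less hindered carbonyl, with the same facial preference as in step 6, to give (4R,4aS,8aS)-4-hydroxy-6-(2-hydroxypropan-2-yl)-4,8a-dimethyl-3,4,4a,5,8,8a-hexahydronaphthalen-1(2H)-one F2. KN(SiMe3)2 (3.2 equiv) and PhNTf2 convert F2, which can enolize only toward C2, into the enol triflate, so the route is rejoined at 11 without passing through 10.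

## Further compounds

F1 | step 7 | (4aS,8aS)-7-(2-hydroxypropan-2-yl)-4a-methyl-2,3,4a,5,8,8a-hexahydronaphthalene-1,4-dione | O=C1CCC(=O)[C@H]2CC(C(C)(C)O)=CC[C@]12C
F2 | step 7 | (4R,4aS,8aS)-4-hydroxy-6-(2-hydroxypropan-2-yl)-4,8a-dimethyl-3,4,4a,5,8,8a-hexahydronaphthalen-1(2H)-one | O=C1CC[C@@](C)(O)[C@H]2CC(C(C)(C)O)=CC[C@]12C
F3 | step 10 | 2,4,6-trihydroxy-5-[3-methyl-1-(morpholin-4-yl)butyl]benzene-1,3-dicarbaldehyde (racemic) | CC(C)CC(N1CCOCC1)c1c(O)c(C=O)c(O)c(C=O)c1O
F4 | step 11 | 2-[(1S)-1-[(4R,4aS,8aS)-4-hydroxy-6-(2-hydroxypropan-2-yl)-4,8a-dimethyl-3,4,4a,5,8,8a-hexahydronaphthalen-1-yl]-3-methylbutyl]benzene-1,3,5-triol | CC(C)C[C@H](c1c(O)cc(O)cc1O)C1=CC[C@@](C)(O)[C@H]2CC(C(C)(C)O)=CC[C@]12C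
F5 | step 11 | 2-[(1S)-1-[(1R,4R,4aS,6S,8aR)-4-hydroxy-6-(2-hydroxypropan-2-yl)-4,8a-dimethyldecahydronaphthalen-1-yl]-3-methylbutyl]benzene-1,3,5-triol | CC(C)C[C@H](c1c(O)cc(O)cc1O)[C@H]1CC[C@@](C)(O)[C@H]2C[C@@H](C(C)(C)O)CC[C@]12C
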